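# Proposed total synthesis of epimedonin J

Assumption: "prenyl" means 3-methylbut-2-en-1-yl, TIPS triisopropylsilyl, MOM methoxymethyl; ring positions follow chromone numbering (O1, C2–C4, C4a, C5–C8, C8a; ring B′ primed); the terminal aryl ynol ether 18 is assumed to survive brief handling as a cold ethereal solution.

## Analysis of the target

Epimedonin J (23) is a 2-aryloxychromone. Ring A is fused to the pyranone ring C, and C2 is joined through an ether oxygen to a second benzene ring (ring B′). Ring A carries hydroxyls at C5 and C7 and a prenyl group at C8; ring B′ carries a hydroxyl at C4′ and a prenyl group at C3′. There is no stereocentre, and both alkenes end in two methyl groups, so no configuration has to be set.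

Each prenyl group sits ortho to a phenol, so acids and electrophiles can close a chroman or dihydrobenzofuran. The C2–O–aryl unit is a vinylogous aryl carbonate, so amines or alkoxides can add at C2 and expel the phenoxide.

The difficulty is twofold. Ring A derives from a phloroglucinol whose three oxygens are equivalent, yet the ring oxygen O1 must be the one next to the prenyl group (C8, not C6). The C2–O–aryl bond also lies outside ordinary flavone chemistry.

The strategy rests on C4. It is a carbonyl carbon bonded only to C4a of ring A and to C3, while C3 is a CH and C2 carries two oxygens. C4 can therefore come from carbon monoxide, and C3–C2 with the exocyclic oxygen from an aryl ethynyl ether.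

## Retrosynthetic reasoning

**Protecting groups (23 ⇐ 22 ⇐ 21).** Only oxygen–protecting-group bonds are cut. The C5 oxygen must be masked in the ring-forming step so that the other ortho oxygen closes the ring. The C4′ oxygen must be masked because the ynol ether is made with an alkyllithium. A silyl ether at C5 and an acetal at C4′ come off under buffered fluoride and mild acid respectively. The acid step is placed last, so its by-products are volatile.

**Ring C (21 ⇐ 8 + 19 + 18).** The cuts are C4a–C4, C4–C3 and O1–C2. These three bonds are chosen because C4 has no substituent but oxygen and so maps onto carbon monoxide 19, while C2 and C3 map onto the alkyne carbons of 18 with the aryloxy oxygen already attached. One operation then closes ring C and joins the two aryl halves, each already carrying its prenyl group, so no late C-prenylation is needed. The forward reaction must take up CO before alkynyl transfer, close the ynone 20 in the 6-endo mode, keep the aryloxy group, and close through the hydroxyl next to the prenyl group. The last point is settled by the substitution of 8: its iodine lies between a free hydroxyl and the silyl ether.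

**Ring A fragment (8 ⇐ 7 ⇐ 6 ⇐ 3 + 4; 3 ⇐ 2 ⇐ 1).** The C–I bond is cut first. Diol 7 has a mirror plane through the prenyl carbon and the silyloxy carbon, so its two free ring positions are equivalent and mono-iodination can give only 8. The prenyl C–C bond is cut between the two oxygens that later become O1 and the C7 hydroxyl. Two acetal ethers in 3 direct lithiation to exactly that carbon (aryllithium 5), which is alkylated with 4. The third oxygen carries the silyl group from the first step, so phloroglucinol 1 is desymmetrised once, by a statistical monosilylation to 2.

**Ring B′ fragment (18 ⇐ 17 ⇐ 16 ⇐ 14 + 15; 14 ⇐ 13 ⇐ 11 + 4; 11 ⇐ 10 ⇐ 9).** The O–C(sp) bond is cut. Phenol 14 adds to the two-carbon unit of 15 to give the dichlorovinyl ether 16, which is converted through acetylide 17 into 18. The prenyl group of 14 is again placed by directed metalation (aryllithium 12), ortho to the acetal ether of 11. The para oxygen is held as a silyl ether that is removed in 13 before the ynol ether is built. Hydroquinone 9 is monosilylated to 10 at the start.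

## Alternatives that were turned down

**Alternative 1:** Both prenyl C–C bonds (C8–CH2 and C3′–CH2) are disconnected back to oxygen. The precursor A2 is a 2-aryloxychromone with a prenyl ether at O5 and a 1,1-dimethylallyl ether at O4′. Heating it with a Lewis-acidic europium tris(β-diketonate) should move the first group to C6 by a Claisen shift and on to C8 by a Cope shift, and the second to C3′ by a Claisen shift, giving the 7-O-MOM ether A1.
- For it: both prenyl groups appear in one late step, so no prenyl alkene passes through iodination, organolithium or acid steps. On that point it is stronger than the chosen route.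
- Against it: the C6 dienone can tautomerise before the Cope shift, so C6 products leak in. The tertiary allyl ether can ionise under the Lewis acid. Two different rearrangements must run cleanly at one temperature. The 2-aryloxychromone core of A2 still has to be made by some other C–O or C–C construction.
- Comparison: the chosen route is more convergent and fixes the C8 position by the structure of 8 rather than by a rate competition.

**Alternative 2:** Ring A is built from acyclic parts. The siloxydiene A4 adds to the alkoxy ynone A5, forming C5–C6 and C4a–C8a, and loss of a silyl methyl ether aromatises the ring to the acetophenone A3.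
- For it: the substitution pattern of ring A, with the prenyl group between two oxygens, follows from the diene without desymmetrising a phloroglucinol and without a halogenation. On that point it is stronger.
- Against it: A3 contains only ring A, C4 and C3. Ring C and the C2–O–aryl bond would need several further steps, and the usual route through a 2-sulfonylchromone requires an oxidation that the prenyl alkene does not tolerate. The C5 oxygen emerges as an ethyl ether, whose cleavage needs a strong Lewis acid next to a prenyl phenol. The regiochemistry of a push–pull alkyne with a 2-substituted diene is not assured.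
- Comparison: the chosen route forms ring C and attaches ring B′ in one step from two fragments of similar size.

**Alternative 3:** The same two ring-C bonds to the alkyne are made without a metal. The benzodioxinone A7 is irradiated or heated to extrude its acetonide ketone. The resulting quinone ketene adds the ynol ether 18 across O1 and C4, forming O1–C2 and C3–C4, to give the tris-MOM ether A6.
- For it: no palladium and no CO gas; the same convergence; one type of protecting group and therefore one final deprotection. On these points it is as strong or stronger.
- Against it: ketenes and ynol ethers also combine in a [2+2] sense to cyclobutenones. Thermal opening of an aromatic dioxinone needs temperatures that 18 would not survive. Irradiation near 300 nm exposes two prenyl alkenes and an aryl ynol ether to photochemistry. The regiochemical problem is only moved: in making A7 the acetonide must form on the oxygen next to the prenyl group, and directed metalation of a protected dioxinone would favour C6 over C8.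
- Comparison: the chosen route settles the same question by the symmetry of 7 and by the silyl group, and every elementary step of its key reaction has a close catalytic analogy.

Key step: step 12

## Route

**Step 1**
Reactants: 1 phloroglucinol (3 equiv)
Product: 2 5-(triisopropylsilyloxy)benzene-1,3-diol
Conditions: TIPSCl (1.0 equiv), imidazole, DMF, 0 °C → rt
Reagents that add atoms: triisopropylsilyl chloride, CC(C)[Si](Cl)(C(C)C)C(C)C
Why: Statistical monosilylation of a symmetric triol with a bulky silyl chloride; the excess of 1 suppresses bis-silylation and is removed by aqueous extraction.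

**Step 2**
Reactants: 2 5-(triisopropylsilyloxy)benzene-1,3-diol
Product: 3 [3,5-bis(methoxymethoxy)phenoxy]triisopropylsilane
Conditions: MOMCl (2.6 equiv), i-Pr2NEt, CH2Cl2, 0 °C → rt
Reagents that add atoms: chloromethyl methyl ether, COCCl
Why: O-alkylation of both phenols (MOM protection) under amine base; the two acetal ethers serve as a pair of directing groups for the next step and the aryl silyl ether is inert.

**Step 3**
Reactants: 3 [3,5-bis(methoxymethoxy)phenoxy]triisopropylsilane; 4 prenyl bromide
Product: 6 [3,5-bis(methoxymethoxy)-4-(3-methylbut-2-enyl)phenoxy]triisopropylsilane, via aryllithium 5 (not isolated)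
Conditions: n-BuLi (1.2 equiv), THF, 0 °C; then CuI (10 mol %), 4, −78 °C → rt
Reagents that add atoms: none
Why: Directed ortho-metalation at the carbon flanked by both MOM ethers (cooperative chelation; the bulky silyl ether does not direct), then copper-catalysed SN2 allylation, which should give the linear prenyl arene.

**Step 4**
Reactants: 6 [3,5-bis(methoxymethoxy)-4-(3-methylbut-2-enyl)phenoxy]triisopropylsilane
Product: 7 2-(3-methylbut-2-enyl)-5-(triisopropylsilyloxy)benzene-1,3-diol
Conditions: HCl (3 M aq.), MeOH, rt → 40 °C
Reagents that add atoms: none
Why: Acid-catalysed acetal exchange with methanol removes both MOM groups; the aryl TIPS ether is stable to dilute acid, and the moderate temperature is chosen to avoid chroman formation.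

**Step 5**
Reactants: 7 2-(3-methylbut-2-enyl)-5-(triisopropylsilyloxy)benzene-1,3-diol
Product: 8 4-iodo-2-(3-methylbut-2-enyl)-5-(triisopropylsilyloxy)benzene-1,3-diol
Conditions: I2 (1.0 equiv), NaHCO3, THF/H2O, 0 °C
Reagents that add atoms: iodine, II
Why: Electrophilic aromatic iodination of a phloroglucinol-type phenol through its phenoxide; the two free ring positions of 7 are equivalent by mirror symmetry, so one mono-iodide is possible. The ring carbon, ortho/para to three oxygens, should be far more nucleophilic than the trisubstituted alkene, and one equivalent of iodine limits di-iodination.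

**Step 6**
Reactants: 9 hydroquinone (3 equiv)
Product: 10 4-(triisopropylsilyloxy)phenol
Conditions: TIPSCl (1.0 equiv), imidazole, DMF, 0 °C → rt
Reagents that add atoms: triisopropylsilyl chloride, CC(C)[Si](Cl)(C(C)C)C(C)C
Why: Statistical monosilylation of a symmetric diol; the excess of 9 is washed out with water.

**Step 7**
Reactants: 10 4-(triisopropylsilyloxy)phenol
Product: 11 [4-(methoxymethoxy)phenoxy]triisopropylsilane
Conditions: MOMCl (1.3 equiv), i-Pr2NEt, CH2Cl2, 0 °C → rt
Reagents that add atoms: chloromethyl methyl ether, COCCl
Why: MOM protection of the remaining phenol; it installs the only directing group of the ring on the oxygen that becomes the C4′ hydroxyl.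

**Step 8**
Reactants: 11 [4-(methoxymethoxy)phenoxy]triisopropylsilane; 4 prenyl bromide
Product: 13 [4-(methoxymethoxy)-3-(3-methylbut-2-enyl)phenoxy]triisopropylsilane, via aryllithium 12 (not isolated)
Conditions: n-BuLi (1.2 equiv), TMEDA, THF, 0 °C; then CuI (10 mol %), 4, −78 °C → rt
Reagents that add atoms: none
Why: Directed ortho-metalation next to the MOM ether (both ortho positions are equivalent and the silyl ether does not direct), then copper-catalysed SN2 allylation places the prenyl group ortho to the future C4′ oxygen.

**Step 9**
Reactants: 13 [4-(methoxymethoxy)-3-(3-methylbut-2-enyl)phenoxy]triisopropylsilane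
Product: 14 4-(methoxymethoxy)-3-(3-methylbut-2-enyl)phenol
Conditions: TBAF (1.1 equiv), AcOH (1.1 equiv), THF, 0 °C
Reagents that add atoms: none
Why: Fluoride-driven cleavage of the aryl silyl ether; the MOM ether and the alkene are inert to buffered fluoride.

**Step 10**
Reactants: 14 4-(methoxymethoxy)-3-(3-methylbut-2-enyl)phenol; 15 trichloroethylene
Product: 16 4-[(E)-1,2-dichlorovinyloxy]-1-(methoxymethoxy)-2-(3-methylbut-2-enyl)benzene
Conditions: K2CO3, DMF, 70 °C
Reagents that add atoms: none
Why: Base-mediated dehydrochlorination of 15 to dichloroacetylene and anti addition of the phenoxide gives the (E)-1,2-dichlorovinyl ether, the established first stage of ynol ether synthesis from phenols.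

**Step 11**
Reactants: 16 4-[(E)-1,2-dichlorovinyloxy]-1-(methoxymethoxy)-2-(3-methylbut-2-enyl)benzene
Product: 18 4-ethynyloxy-1-(methoxymethoxy)-2-(3-methylbut-2-enyl)benzene, via lithium acetylide 17 (not isolated)
Conditions: n-BuLi (2.2 equiv), Et2O, −78 → −40 °C; then MeOH, −78 °C; kept as a cold solution
Reagents that add atoms: none
Why: Vinylic deprotonation and loss of chloride give the chloroalkyne, chlorine–lithium exchange gives the acetylide 17, and cold protonation gives the terminal ynol ether (the known dichlorovinyl ether route to ynol ethers); at −78 °C without a diamine the MOM group should not direct ring lithiation.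

**Step 12**
Reactants: 8 4-iodo-2-(3-methylbut-2-enyl)-5-(triisopropylsilyloxy)benzene-1,3-diol; 19 carbon monoxide; 18 4-ethynyloxy-1-(methoxymethoxy)-2-(3-methylbut-2-enyl)benzene (1.5 equiv)
Product: 21 7-hydroxy-2-[4-(methoxymethoxy)-3-(3-methylbut-2-enyl)phenoxy]-8-(3-methylbut-2-enyl)-5-(triisopropylsilyloxy)-4H-chromen-4-one, via hydroxyaryl ynone 20 (not isolated)
Conditions: Pd(PPh3)2Cl2 (5 mol %), Et3N (3 equiv), CO (1 atm), THF, 50 °C
Reagents that add atoms: none
Why: Pd(PPh3)2Cl2 is reduced in the flask to zerovalent palladium, which inserts into the C–I bond of 8; CO insertion gives the aroylpalladium iodide, and Et3N-assisted transfer of the alkynyl group of 18 followed by reductive elimination gives the ynone 20 (C4a–C4 and C4–C3). The closest known reaction type is the palladium-catalysed carbonylative Sonogashira coupling of 2-iodophenols with terminal alkynes with cyclisation in the same pot to chromones and flavones; the ynol ether is an unusual but mechanistically ordinary alkyne partner. Ring C closes by 6-endo-dig oxa-Michael addition of the hydroxyl ortho to the acyl group to the aryloxy-bearing alkyne carbon, followed by protonation at C3 (O1–C2). That carbon is both the β-carbon of the ynone and the oxocarbenium-like carbon of the ynol ether, whereas the α-carbon is the electron-rich end of the push–pull alkyne, so 5-exo-dig closure to an aurone has no driving force. No stereocentre is formed. Carbonylative rather than direct coupling is favoured by the electron-rich, doubly ortho-substituted aryl group, which should migrate to CO quickly and couple directly only slowly. Only the hydroxyl between the prenyl group and the acyl carbon is ortho to the acyl group (the other ortho oxygen is silylated and the second hydroxyl is para), so O1 is fixed next to the prenyl group and the prenyl group at C8. A tertiary amine is used because a secondary amine would add to 20 or to C2 of 21 and expel the aryloxide.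

**Step 13**
Reactants: 21 7-hydroxy-2-[4-(methoxymethoxy)-3-(3-methylbut-2-enyl)phenoxy]-8-(3-methylbut-2-enyl)-5-(triisopropylsilyloxy)-4H-chromen-4-one
Product: 22 5,7-dihydroxy-2-[4-(methoxymethoxy)-3-(3-methylbut-2-enyl)phenoxy]-8-(3-methylbut-2-enyl)-4H-chromen-4-one
Conditions: TBAF (1.2 equiv), AcOH (1.5 equiv), THF, 0 °C
Reagents that add atoms: none
Why: Fluoride cleavage of the silyl ether peri to the carbonyl, an activated aryl silyl ether; the acetic acid buffer keeps the phenols protonated and keeps basic nucleophiles away from C2.

**Step 14**
Reactants: 22 5,7-dihydroxy-2-[4-(methoxymethoxy)-3-(3-methylbut-2-enyl)phenoxy]-8-(3-methylbut-2-enyl)-4H-chromen-4-one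
Product: 23 epimedonin J
Conditions: HCl (3 M aq.), MeOH, rt → 40 °C
Reagents that add atoms: none
Why: Acid-catalysed acetal exchange removes the MOM group, as is routine for prenylated flavonoids; dilute acid and moderate temperature are chosen to spare the two ortho-prenyl phenols and the C2 aryloxy group.

## Compound list

1 | phloroglucinol (benzene-1,3,5-triol) | Oc1cc(O)cc(O)c1 | starting material
2 | 5-(triisopropylsilyloxy)benzene-1,3-diol | CC(C)[Si](Oc1cc(O)cc(O)c1)(C(C)C)C(C)C | intermediate
3 | [3,5-bis(methoxymethoxy)phenoxy]triisopropylsilane | COCOc1cc(OCOC)cc(O[Si](C(C)C)(C(C)C)C(C)C)c1 | intermediate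
4 | prenyl bromide (1-bromo-3-methylbut-2-ene) | CC(C)=CCBr | starting material
5 | [2,6-bis(methoxymethoxy)-4-(triisopropylsilyloxy)phenyl]lithium | [Li]c1c(OCOC)cc(O[Si](C(C)C)(C(C)C)C(C)C)cc1OCOC | intermediate
6 | [3,5-bis(methoxymethoxy)-4-(3-methylbut-2-enyl)phenoxy]triisopropylsilane | COCOc1cc(O[Si](C(C)C)(C(C)C)C(C)C)cc(OCOC)c1CC=C(C)C | intermediate
7 | 2-(3-methylbut-2-enyl)-5-(triisopropylsilyloxy)benzene-1,3-diol | CC(C)=CCc1c(O)cc(O[Si](C(C)C)(C(C)C)C(C)C)cc1O | intermediate
8 | 4-iodo-2-(3-methylbut-2-enyl)-5-(triisopropylsilyloxy)benzene-1,3-diol | CC(C)=CCc1c(O)cc(O[Si](C(C)C)(C(C)C)C(C)C)c(I)c1O | intermediate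
9 | hydroquinone (benzene-1,4-diol) | Oc1ccc(O)cc1 | starting material
10 | 4-(triisopropylsilyloxy)phenol | CC(C)[Si](Oc1ccc(O)cc1)(C(C)C)C(C)C | intermediate
11 | [4-(methoxymethoxy)phenoxy]triisopropylsilane | COCOc1ccc(O[Si](C(C)C)(C(C)C)C(C)C)cc1 | intermediate
12 | [2-(methoxymethoxy)-5-(triisopropylsilyloxy)phenyl]lithium | [Li]c1cc(O[Si](C(C)C)(C(C)C)C(C)C)ccc1OCOC | intermediate
13 | [4-(methoxymethoxy)-3-(3-methylbut-2-enyl)phenoxy]triisopropylsilane | COCOc1ccc(O[Si](C(C)C)(C(C)C)C(C)C)cc1CC=C(C)C | intermediate
14 | 4-(methoxymethoxy)-3-(3-methylbut-2-enyl)phenol | COCOc1ccc(O)cc1CC=C(C)C | intermediate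
15 | trichloroethylene | ClC=C(Cl)Cl | starting material
16 | 4-[(E)-1,2-dichlorovinyloxy]-1-(methoxymethoxy)-2-(3-methylbut-2-enyl)benzene | Cl/C=C(/Cl)Oc1ccc(OCOC)c(CC=C(C)C)c1 | intermediate
17 | lithium [4-(methoxymethoxy)-3-(3-methylbut-2-enyl)phenoxy]acetylide | [Li]C#COc1ccc(OCOC)c(CC=C(C)C)c1 | intermediate
18 | 4-ethynyloxy-1-(methoxymethoxy)-2-(3-methylbut-2-enyl)benzene | C#COc1ccc(OCOC)c(CC=C(C)C)c1 | intermediate
19 | carbon monoxide | [C-]#[O+] | starting material
20 | 1-[2,4-dihydroxy-3-(3-methylbut-2-enyl)-6-(triisopropylsilyloxy)phenyl]-3-[4-(methoxymethoxy)-3-(3-methylbut-2-enyl)phenoxy]prop-2-yn-1-one | CC(C)=CCc1c(O)cc(O[Si](C(C)C)(C(C)C)C(C)C)c(C(=O)C#COc2ccc(OCOC)c(CC=C(C)C)c2)c1O | intermediate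
21 | 7-hydroxy-2-[4-(methoxymethoxy)-3-(3-methylbut-2-enyl)phenoxy]-8-(3-methylbut-2-enyl)-5-(triisopropylsilyloxy)-4H-chromen-4-one | CC(C)=CCc1cc(Oc2cc(=O)c3c(O[Si](C(C)C)(C(C)C)C(C)C)cc(O)c(CC=C(C)C)c3o2)ccc1OCOC | intermediate
22 | 5,7-dihydroxy-2-[4-(methoxymethoxy)-3-(3-methylbut-2-enyl)phenoxy]-8-(3-methylbut-2-enyl)-4H-chromen-4-one | CC(C)=CCc1cc(Oc2cc(=O)c3c(O)cc(O)c(CC=C(C)C)c3o2)ccc1OCOC | intermediate
23 | epimedonin J, 5,7-dihydroxy-2-[4-hydroxy-3-(3-methylbut-2-enyl)phenoxy]-8-(3-methylbut-2-enyl)-4H-chromen-4-one | CC(C)=CCc1cc(Oc2cc(=O)c3c(O)cc(O)c(CC=C(C)C)c3o2)ccc1O | target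

## Step count and least certain steps

Total step count: 14 (ring A fragment: steps 1–5; ring B′ fragment: steps 6–11; steps 12–14 after the union).
Longest linear sequence: 9 steps (hydroquinone 9 to 23 through steps 6–14).

**Step 12 (key step).** The most likely failures are loss of the ynol ether by hydration or oligomerisation under palladium and ammonium salt before it is transferred, direct alkynylation without CO uptake followed by closure to a benzofuran, and capture of the aroylpalladium species by a free phenol of a second molecule. They are likely because oxidative addition at the hindered, very electron-rich iodide is slow, which leaves the fragile alkyne waiting in a warm basic medium.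

Fallback: nucleophilic acyl substitution replaces alkynyl transfer at palladium. Setting out from 8, palladium-catalysed aminocarbonylation with N,O-dimethylhydroxylamine hydrochloride (Pd(OAc)2, Xantphos, Et3N, CO 1 atm, toluene, 80 °C) should give the Weinreb amide 2,4-dihydroxy-N-methoxy-N-methyl-3-(3-methylbut-2-enyl)-6-(triisopropylsilyloxy)benzamide F1. Its two phenols are deprotonated with LiN(SiMe3)2 (2 equiv, THF, −78 °C), and the lithium acetylide 17, made from 16 as in step 11 but not protonated, is added. The chelated adduct should collapse on aqueous NH4Cl work-up to the ynone 20, which is closed with Et3N in THF; the route is rejoined at 21. The ynol ether is then handled only as its acetylide at low temperature, and CO still supplies C4.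

**Step 5.** Iodocycloetherification can compete: the iodonium ion of the prenyl alkene is captured by a flanking hydroxyl. Over-iodination at the second equivalent ring position is the other risk. Both arise because the electrophile meets an alkene with an internal nucleophile in the same molecule.

Fallback: the order is changed so that no free hydroxyl is present. Setting out from 6, iodination with N-iodosuccinimide in MeCN at 0 °C should give [2-iodo-3,5-bis(methoxymethoxy)-4-(3-methylbut-2-enyl)phenoxy]triisopropylsilane F2, in which the alkene has no neighbouring nucleophile. Removal of both MOM groups with HCl in MeOH, as in step 4, returns to the route at 8.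

**Step 11.** The terminal aryl ynol ether can polymerise or hydrate on concentration, chromatography or storage, because the electron-rich alkyne is protonated easily and has no substituent at its terminus.

Fallback: a storable silyl-capped form is used. Setting out from 16, the acetylide 17 is generated as before and quenched with Me3SiCl to give trimethyl{[4-(methoxymethoxy)-3-(3-methylbut-2-enyl)phenoxy]ethynyl}silane F3, which can be purified and kept. Just before step 12 the silyl group is removed with catalytic K2CO3 in MeOH at 0 °C; the alkyne is extracted into pentane, dried and exchanged into THF without concentration to dryness, which returns to the route at 18.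

**Step 14.** Under Brønsted acid a prenyl alkene can be protonated and captured by the neighbouring hydroxyl (C7 or C4′) to give a chroman, and methanol can exchange with the aryloxy group at C2 of the protonated chromone. Both are possible because the last intermediate carries all sensitive groups unprotected.

Fallback: silyl transfer replaces protic acetal cleavage. Setting out from 21, Me3SiOTf with 2,2′-bipyridyl in CH2Cl2 at 0 °C should exchange the MOM group for a trimethylsilyl group and silylate the C7 hydroxyl. This gives 2-[3-(3-methylbut-2-enyl)-4-(trimethylsilyloxy)phenoxy]-8-(3-methylbut-2-enyl)-5-(triisopropylsilyloxy)-7-(trimethylsilyloxy)-4H-chromen-4-one F4. One treatment with TBAF and AcOH in THF at 0 °C then removes all three silyl groups; the route is rejoined at 23 without passing 22 and without methanol or mineral acid.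

## Further compounds

F1 | step 12 | 2,4-dihydroxy-N-methoxy-N-methyl-3-(3-methylbut-2-enyl)-6-(triisopropylsilyloxy)benzamide | CON(C)C(=O)c1c(O)c(CC=C(C)C)c(O)cc1O[Si](C(C)C)(C(C)C)C(C)C
F2 | step 5 | [2-iodo-3,5-bis(methoxymethoxy)-4-(3-methylbut-2-enyl)phenoxy]triisopropylsilane | COCOc1cc(O[Si](C(C)C)(C(C)C)C(C)C)c(I)c(OCOC)c1CC=C(C)C
F3 | step 11 | trimethyl{[4-(methoxymethoxy)-3-(3-methylbut-2-enyl)phenoxy]ethynyl}silane | C[Si](C)(C)C#COc1ccc(OCOC)c(CC=C(C)C)c1
F4 | step 14 | 2-[3-(3-methylbut-2-enyl)-4-(trimethylsilyloxy)phenoxy]-8-(3-methylbut-2-enyl)-5-(triisopropylsilyloxy)-7-(trimethylsilyloxy)-4H-chromen-4-one | CC(C)=CCc1cc(Oc2cc(=O)c3c(O[Si](C(C)C)(C(C)C)C(C)C)cc(O[Si](C)(C)C)c(CC=C(C)C)c3o2)ccc1O[Si](C)(C)C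
A1 | alternative 1 | 7-O-methoxymethyl ether of epimedonin J | CC(C)=CCc1cc(Oc2cc(=O)c3c(O)cc(OCOC)c(CC=C(C)C)c3o2)ccc1O
A2 | alternative 1 | 7-(methoxymethoxy)-5-(3-methylbut-2-enyloxy)-2-[4-(2-methylbut-3-en-2-yloxy)phenoxy]-4H-chromen-4-one | C=CC(C)(C)Oc1ccc(Oc2cc(=O)c3c(OCC=C(C)C)cc(OCOC)cc3o2)cc1
A3 | alternative 2 | 1-[6-ethoxy-2,4-dihydroxy-3-(3-methylbut-2-enyl)phenyl]ethanone | CCOc1cc(O)c(CC=C(C)C)c(O)c1C(C)=O
A4 | alternative 2 | 1-methoxy-2-(3-methylbut-2-enyl)-1,3-bis(trimethylsilyloxy)buta-1,3-diene | COC(O[Si](C)(C)C)=C(CC=C(C)C)C(=C)O[Si](C)(C)C
A5 | alternative 2 | 4-ethoxybut-3-yn-2-one | CCOC#CC(C)=O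
A6 | alternative 3 | 5,7,4′-tris-O-methoxymethyl ether of epimedonin J | CC(C)=CCc1cc(Oc2cc(=O)c3c(OCOC)cc(OCOC)c(CC=C(C)C)c3o2)ccc1OCOC
A7 | alternative 3 | 5,7-bis(methoxymethoxy)-2,2-dimethyl-8-(3-methylbut-2-enyl)-4H-1,3-benzodioxin-4-one | CC1(C)OC(=O)c2c(OCOC)cc(OCOC)c(CC=C(C)C)c2O1
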